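**Retrosynthetic overview**
1. Target 19 ⇐ global acid deprotection (three MOM ethers and one TBS ether) of benzophenone 18.
2. Benzoyl C–C bond ⇐ directed ortho-lithiation of arene 15 and acylation with a Weinreb benzamide.
3. 1,1-Disubstituted alkene ⇐ Wittig methylenation of α-silyloxy ketone 13; the ketone comes from ester 9 through an in-situ Weinreb amide and a homoprenyl Grignard reagent.
4. Ar–CH2 bond and the stereocentre ⇐ Cu-catalysed opening of methyl (R)-glycidate at C3 by the aryl Grignard of tris-MOM phloroglucinol; the C–O stereocentre is bought and never touched.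
5. No ring is formed: both benzene rings come from commercial materials (phloroglucinol and N-methoxy-N-methylbenzamide).

Assumption: the stereocentre in the given SMILES is (R) by CIP analysis. n-BuLi, MgBr2·OEt2, CuI, i-PrMgCl, Mg, KHMDS, amine bases and solvents are left unnumbered because none of their non-hydrogen atoms ends up in an isolated product.

**Step 1**
Reactants: 1 phloroglucinol; 2 chloromethyl methyl ether
Product: 3 1,3,5-tris(methoxymethoxy)benzene
Conditions: MOMCl (3.6 eq), i-Pr2NEt (4 eq), CH2Cl2, 0 °C → rt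
Reagents that add atoms: 2 chloromethyl methyl ether, COCCl
Why: Threefold O-alkylation (Williamson-type acetal ether formation) of the phenols installs MOM groups that later direct ortho-lithiation.

**Step 2**
Reactants: 3 1,3,5-tris(methoxymethoxy)benzene; 4 methyl (R)-oxirane-2-carboxylate
Product: 7 methyl (2R)-2-hydroxy-3-[2,4,6-tris(methoxymethoxy)phenyl]propanoate, via aryllithium 5 (not isolated), via arylmagnesium bromide 6 (not isolated)
Conditions: n-BuLi (1.05 eq), THF, 0 °C; MgBr2·OEt2, 0 °C; CuI (10 mol %), then 4 (0.8 eq), −40 → −20 °C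
Reagents that add atoms: 4 methyl (R)-glycidate, COC(=O)[C@H]1CO1
Why: Directed ortho-metalation between two OMOM groups, Li→Mg transmetalation and Cu-catalysed SN2 epoxide opening at the unsubstituted C3 of the glycidate give the aryl-lactate; the C2–O stereocentre is not involved, so (R) is retained.

**Step 3**
Reactants: 7 methyl (2R)-2-hydroxy-3-[2,4,6-tris(methoxymethoxy)phenyl]propanoate; 8 tert-butyldimethylsilyl chloride
Product: 9 methyl (2R)-2-[(tert-butyldimethylsilyl)oxy]-3-[2,4,6-tris(methoxymethoxy)phenyl]propanoate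
Conditions: TBSCl, imidazole, DMF, rt
Reagents that add atoms: 8 TBSCl, CC(C)(C)[Si](C)(C)Cl
Why: Standard silylation of the secondary alcohol, needed so the later Grignard, ylide and organolithium steps see no free OH.

**Step 4**
Reactants: 9 methyl (2R)-2-[(tert-butyldimethylsilyl)oxy]-3-[2,4,6-tris(methoxymethoxy)phenyl]propanoate; 10 N,O-dimethylhydroxylamine hydrochloride; 11 5-bromo-2-methylpent-2-ene (used as its Grignard reagent)
Product: 13 (2R)-2-[(tert-butyldimethylsilyl)oxy]-7-methyl-1-[2,4,6-tris(methoxymethoxy)phenyl]oct-6-en-3-one, via Weinreb amide 12 (not isolated)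
Conditions: 10 (1.5 eq), i-PrMgCl (3.0 eq), THF, −20 → 0 °C; then 4-methylpent-3-enylMgBr (from 11, Mg, THF; 2.5 eq), 0 °C → rt
Reagents that add atoms: 11 5-bromo-2-methylpent-2-ene, CC(C)=CCCBr (delivered as CC(C)=CCC[Mg]Br)
Why: Ester aminolysis by the magnesium amide gives the Weinreb amide in situ, and Grignard addition stops at the chelated tetrahedral intermediate (Weinreb ketone synthesis), so no tertiary alcohol forms and the α-stereocentre is not enolised.

**Step 5**
Reactants: 13 (2R)-2-[(tert-butyldimethylsilyl)oxy]-7-methyl-1-[2,4,6-tris(methoxymethoxy)phenyl]oct-6-en-3-one; 14 methyltriphenylphosphonium bromide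
Product: 15 tert-butyldimethyl({(2R)-7-methyl-3-methylidene-1-[2,4,6-tris(methoxymethoxy)phenyl]oct-6-en-2-yl}oxy)silane
Conditions: Ph3PCH3Br (3 eq), KHMDS (2.8 eq), THF, 0 °C; then 13, 0 °C → rt
Reagents that add atoms: 14 methyltriphenylphosphonium bromide, C[P+](c1ccccc1)(c1ccccc1)c1ccccc1.[Br-]
Why: Wittig methylenation with the salt-free, weakly basic ylide converts the ketone into the 1,1-disubstituted alkene without epimerising the adjacent silyloxy centre.

**Step 6**
Reactants: 15 tert-butyldimethyl({(2R)-7-methyl-3-methylidene-1-[2,4,6-tris(methoxymethoxy)phenyl]oct-6-en-2-yl}oxy)silane; 16 N-methoxy-N-methylbenzamide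
Product: 18 (3-{(2R)-2-[(tert-butyldimethylsilyl)oxy]-7-methyl-3-methylideneoct-6-en-1-yl}-2,4,6-tris(methoxymethoxy)phenyl)(phenyl)methanone, via aryllithium 17 (not isolated)
Conditions: n-BuLi (1.2 eq), THF, 0 °C, 1 h; then 16, −78 °C → rt
Reagents that add atoms: 16 N-methoxy-N-methylbenzamide, CON(C)C(=O)c1ccccc1
Why: Directed ortho-metalation at one of the two equivalent ring CH positions (each flanked by two OMOM groups) followed by Weinreb acylation gives the diaryl ketone without over-addition; the side chain carries no electrophile or acidic OH at this stage.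

**Step 7**
Reactants: 18 (3-{(2R)-2-[(tert-butyldimethylsilyl)oxy]-7-methyl-3-methylideneoct-6-en-1-yl}-2,4,6-tris(methoxymethoxy)phenyl)(phenyl)methanone
Product: 19 [2,4,6-trihydroxy-3-[(2R)-2-hydroxy-7-methyl-3-methylideneoct-6-en-1-yl]phenyl](phenyl)methanone
Conditions: anhydrous HCl (1.25 M in MeOH), 0 °C → rt, monitored and quenched with NaHCO3 as soon as complete
Reagents that add atoms: none
Why: Acid-catalysed transacetalisation removes the three phenolic MOM ethers and methanolysis removes the TBS ether in one operation; dilute acid at low temperature is chosen to leave both alkenes and the allylic alcohol intact.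

**Compound list**
1 | phloroglucinol (benzene-1,3,5-triol) | Oc1cc(O)cc(O)c1 | starting material
2 | chloromethyl methyl ether (MOMCl) | COCCl | starting material
3 | 1,3,5-tris(methoxymethoxy)benzene | COCOc1cc(OCOC)cc(OCOC)c1 | intermediate
4 | methyl (R)-oxirane-2-carboxylate (methyl (R)-glycidate) | COC(=O)[C@H]1CO1 | starting material
5 | [2,4,6-tris(methoxymethoxy)phenyl]lithium | [Li]c1c(OCOC)cc(OCOC)cc1OCOC | intermediate
6 | [2,4,6-tris(methoxymethoxy)phenyl]magnesium bromide | Br[Mg]c1c(OCOC)cc(OCOC)cc1OCOC | intermediate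
7 | methyl (2R)-2-hydroxy-3-[2,4,6-tris(methoxymethoxy)phenyl]propanoate | COC(=O)[C@H](O)Cc1c(OCOC)cc(OCOC)cc1OCOC | intermediate
8 | tert-butyldimethylsilyl chloride | CC(C)(C)[Si](C)(C)Cl | starting material
9 | methyl (2R)-2-[(tert-butyldimethylsilyl)oxy]-3-[2,4,6-tris(methoxymethoxy)phenyl]propanoate | COC(=O)[C@H](O[Si](C)(C)C(C)(C)C)Cc1c(OCOC)cc(OCOC)cc1OCOC | intermediate
10 | N,O-dimethylhydroxylamine hydrochloride | CNOC.Cl | starting material
11 | 5-bromo-2-methylpent-2-ene | CC(C)=CCCBr | starting material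
12 | (2R)-2-[(tert-butyldimethylsilyl)oxy]-N-methoxy-N-methyl-3-[2,4,6-tris(methoxymethoxy)phenyl]propanamide | CON(C)C(=O)[C@H](O[Si](C)(C)C(C)(C)C)Cc1c(OCOC)cc(OCOC)cc1OCOC | intermediate
13 | (2R)-2-[(tert-butyldimethylsilyl)oxy]-7-methyl-1-[2,4,6-tris(methoxymethoxy)phenyl]oct-6-en-3-one | CC(C)=CCCC(=O)[C@H](O[Si](C)(C)C(C)(C)C)Cc1c(OCOC)cc(OCOC)cc1OCOC | intermediate
14 | methyltriphenylphosphonium bromide | C[P+](c1ccccc1)(c1ccccc1)c1ccccc1.[Br-] | starting material
15 | tert-butyldimethyl({(2R)-7-methyl-3-methylidene-1-[2,4,6-tris(methoxymethoxy)phenyl]oct-6-en-2-yl}oxy)silane | C=C(CCC=C(C)C)[C@H](O[Si](C)(C)C(C)(C)C)Cc1c(OCOC)cc(OCOC)cc1OCOC | intermediate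
16 | N-methoxy-N-methylbenzamide | CON(C)C(=O)c1ccccc1 | starting material
17 | (3-{(2R)-2-[(tert-butyldimethylsilyl)oxy]-7-methyl-3-methylideneoct-6-en-1-yl}-2,4,6-tris(methoxymethoxy)phenyl)lithium | C=C(CCC=C(C)C)[C@H](O[Si](C)(C)C(C)(C)C)Cc1c(OCOC)cc(OCOC)c([Li])c1OCOC | intermediate
18 | (3-{(2R)-2-[(tert-butyldimethylsilyl)oxy]-7-methyl-3-methylideneoct-6-en-1-yl}-2,4,6-tris(methoxymethoxy)phenyl)(phenyl)methanone | C=C(CCC=C(C)C)[C@H](O[Si](C)(C)C(C)(C)C)Cc1c(OCOC)cc(OCOC)c(C(=O)c2ccccc2)c1OCOC | intermediate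
19 | [2,4,6-trihydroxy-3-[(2R)-2-hydroxy-7-methyl-3-methylideneoct-6-en-1-yl]phenyl](phenyl)methanone (CNP0149425.1) | C=C(CCC=C(C)C)[C@H](O)Cc1c(O)cc(O)c(C(=O)c2ccccc2)c1O | target

**Totals**
Total step count: 7. Longest linear sequence: 7 steps (1 → 3 → 7 → 9 → 13 → 15 → 18 → 19).

**Steps most likely to fail, with fallbacks**

Step 7 is the riskiest. The freed 4-OH sits ortho to the side chain and can add to the protonated 1,1-disubstituted alkene to give a chroman, and the allylic alcohol can ionise. The fallback sets out from 18 and comes back at 19 by separating the two deprotections and avoiding protic acid. TBAF in THF at 0 °C removes the silyl group to give {3-[(2R)-2-hydroxy-7-methyl-3-methylideneoct-6-en-1-yl]-2,4,6-tris(methoxymethoxy)phenyl}(phenyl)methanone F7. The MOM ethers are then cleaved by Lewis-acid-assisted thiolysis (ZnBr2, n-PrSH, CH2Cl2, 0 °C, minutes), which transfers the CH2OMe unit to sulfur under aprotic conditions and gives 19.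

Step 2 comes next. The di-ortho-substituted aryl nucleophile is hindered, and the glycidate ester can be attacked at the carbonyl instead of C3. The fallback sets out from 3 and comes back at 13, replacing the ester electrophile by an ether. Arene 3 is lithiated to 5 as before and treated with BF3·OEt2 and (R)-benzyl glycidyl ether at −78 °C to give (2R)-1-(benzyloxy)-3-[2,4,6-tris(methoxymethoxy)phenyl]propan-2-ol F1. TBSCl/imidazole gives its silyl ether, (2R)-1-(benzyloxy)-2-[(tert-butyldimethylsilyl)oxy]-3-[2,4,6-tris(methoxymethoxy)phenyl]propane F2. Hydrogenolysis (H2, Pd/C, EtOAc) gives (2R)-2-[(tert-butyldimethylsilyl)oxy]-3-[2,4,6-tris(methoxymethoxy)phenyl]propan-1-ol F3. Dess–Martin oxidation gives (2R)-2-[(tert-butyldimethylsilyl)oxy]-3-[2,4,6-tris(methoxymethoxy)phenyl]propanal F4. Addition of 4-methylpent-3-enylmagnesium bromide at −78 °C gives (2R)-2-[(tert-butyldimethylsilyl)oxy]-7-methyl-1-[2,4,6-tris(methoxymethoxy)phenyl]oct-6-en-3-ol F5 as a mixture of C3 epimers. A second Dess–Martin oxidation converges on ketone 13. This route also bypasses the telescoped Weinreb step 4.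

Step 5 is the third. The basic ylide could epimerise the α-silyloxy ketone or react sluggishly at the hindered carbonyl. The fallback sets out from 13 and comes back at 15 by a Peterson olefination. Addition of the weakly basic cerium reagent from Me3SiCH2MgCl/CeCl3 (THF, −78 °C) gives (2R)-2-[(tert-butyldimethylsilyl)oxy]-7-methyl-3-[(trimethylsilyl)methyl]-1-[2,4,6-tris(methoxymethoxy)phenyl]oct-6-en-3-ol F6 as a mixture of C3 epimers. KH in THF at 0 °C then effects syn-elimination of silanolate to give alkene 15.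

**Further compounds**
F1 | step 2 | (2R)-1-(benzyloxy)-3-[2,4,6-tris(methoxymethoxy)phenyl]propan-2-ol | c1ccccc1COC[C@H](O)Cc1c(OCOC)cc(OCOC)cc1OCOC
F2 | step 2 | (2R)-1-(benzyloxy)-2-[(tert-butyldimethylsilyl)oxy]-3-[2,4,6-tris(methoxymethoxy)phenyl]propane | c1ccccc1COC[C@H](O[Si](C)(C)C(C)(C)C)Cc1c(OCOC)cc(OCOC)cc1OCOC
F3 | step 2 | (2R)-2-[(tert-butyldimethylsilyl)oxy]-3-[2,4,6-tris(methoxymethoxy)phenyl]propan-1-ol | OC[C@H](O[Si](C)(C)C(C)(C)C)Cc1c(OCOC)cc(OCOC)cc1OCOC
F4 | step 2 | (2R)-2-[(tert-butyldimethylsilyl)oxy]-3-[2,4,6-tris(methoxymethoxy)phenyl]propanal | O=C[C@H](O[Si](C)(C)C(C)(C)C)Cc1c(OCOC)cc(OCOC)cc1OCOC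
F5 | step 2 | (2R)-2-[(tert-butyldimethylsilyl)oxy]-7-methyl-1-[2,4,6-tris(methoxymethoxy)phenyl]oct-6-en-3-ol (C3 epimer mixture) | CC(C)=CCCC(O)[C@H](O[Si](C)(C)C(C)(C)C)Cc1c(OCOC)cc(OCOC)cc1OCOC
F6 | step 5 | (2R)-2-[(tert-butyldimethylsilyl)oxy]-7-methyl-3-[(trimethylsilyl)methyl]-1-[2,4,6-tris(methoxymethoxy)phenyl]oct-6-en-3-ol (C3 epimer mixture) | CC(C)=CCCC(O)(C[Si](C)(C)C)[C@H](O[Si](C)(C)C(C)(C)C)Cc1c(OCOC)cc(OCOC)cc1OCOC
F7 | step 7 | {3-[(2R)-2-hydroxy-7-methyl-3-methylideneoct-6-en-1-yl]-2,4,6-tris(methoxymethoxy)phenyl}(phenyl)methanone | C=C(CCC=C(C)C)[C@H](O)Cc1c(OCOC)cc(OCOC)c(C(=O)c2ccccc2)c1OCOC
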